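**Plan**

1. Retrosynthesis: once the O7 ethyl group is removed, four bonds of ring A are cut in one operation (C8–C8a, C5–C6, C7–C8, C4a–C5). This leaves a 4-pyranone carrying a 2-diazopropanoyl group, plus ethoxyacetylene.
2. Enabling feature: ring A (C4a, C5, C6, C7, C8, C8a) is fused to the pyranone ring along C4a–C8a and carries OH at C5, H at C6, O at C7 and CH3 at C8. This is the pattern that a methyl-substituted vinylketene and an alkoxyalkyne assemble.
3. Further back: the diazo ketone comes from the pyranone carboxylic acid chloride and diazoethane. The pyranone comes from C4a–C8a bond formation (diketone dianion plus diethyl oxalate) and O1–C8a ring closure. The side chain is cut at C1'–C2' (acetylacetone dianion plus 1-bromotriacontane).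
4. Forward order: the chain is joined first, the pyranone ring is closed second, ring A is closed third, and O7 is dealkylated last.
5. Stereochemistry: the target has no stereocentre. Only regiochemistry (8-methyl, not 6-methyl) matters, and the connectivity of the ring A construction fixes it.

Key step: step 7

Assumption: the side chain is read as unbranched n-hentriacontyl (31 carbons); intermediates 13 and 15 are transient racemates whose stereocentres vanish on aromatisation.

**Route**

Step 1
Reactants: 1 1-triacontanol
Product: 2 1-bromotriacontane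
Conditions: PPh3, CBr4, CH2Cl2/THF, 0 to 35 °C
Reagents that add atoms: carbon tetrabromide, BrC(Br)(Br)Br
Why: Appel bromination; bromide displaces the alkoxyphosphonium leaving group of an unhindered primary alcohol by SN2, and warm solvent keeps the waxy substrate dissolved.

Step 2
Reactants: 3 acetylacetone (pentane-2,4-dione); 2 1-bromotriacontane
Product: 4 pentatriacontane-2,4-dione
Conditions: 3 (1.5 equiv), LiN(iPr)2 (2.1 equiv per 3), THF, 0 °C; then 2 in warm THF, 0 to 40 °C; dilute HCl
Reagents that add atoms: none
Why: Hauser-type dianion alkylation of a 1,3-diketone; the terminal carbanion is the most nucleophilic site of the dianion, so SN2 attack on the primary bromide should give C-alkylation at the methyl group only, and excess dianion suppresses double alkylation.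

Step 3
Reactants: 4 pentatriacontane-2,4-dione; 5 diethyl oxalate
Product: 7 ethyl 6-hentriacontyl-4-oxo-4H-pyran-2-carboxylate, via triketo ester 6 (not isolated)
Conditions: LiN(iPr)2 (3 equiv), THF, 0 °C; (CO2Et)2, -40 to 0 °C; 1 M HCl; then TsOH·H2O (cat.), PhMe, reflux (Dean–Stark)
Reagents that add atoms: none
Why: Claisen acylation of the diketone dianion, which forms kinetically at the methyl rather than the C5 methylene terminus, gives the 2,4,6-trioxo ester; acid then drives cyclodehydration of this 1,3,5-tricarbonyl (C6 enol oxygen onto the C2 keto group) to the 4-pyranone, as in the classical preparations of comanic and chelidonic esters.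

Step 4
Reactants: 7 ethyl 6-hentriacontyl-4-oxo-4H-pyran-2-carboxylate
Product: 8 6-hentriacontyl-4-oxo-4H-pyran-2-carboxylic acid
Conditions: conc. HCl/AcOH (1:3), 100 °C; cool and filter
Reagents that add atoms: water, O
Why: acid-catalysed ester hydrolysis; acidic conditions are chosen because 4-pyranones tolerate acid but are opened by hydroxide, and hot acetic acid dissolves the long-chain ester.

Step 5
Reactants: 8 6-hentriacontyl-4-oxo-4H-pyran-2-carboxylic acid
Product: 9 6-hentriacontyl-4-oxo-4H-pyran-2-carbonyl chloride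
Conditions: (COCl)2 (1.5 equiv), DMF (cat.), CH2Cl2, 0 °C to rt; evaporate, use crude
Reagents that add atoms: oxalyl chloride, O=C(Cl)C(Cl)=O
Why: acid chloride formation through the catalytic chloroiminium (Vilsmeier-type) intermediate; the acid has no alpha hydrogen, and the ring carbonyl of an acceptor-substituted pyranone is a poor nucleophile toward the chlorinating agent.

Step 6
Reactants: 9 6-hentriacontyl-4-oxo-4H-pyran-2-carbonyl chloride
Product: 10 2-(2-diazopropanoyl)-6-hentriacontyl-4H-pyran-4-one
Conditions: CH3CHN2 (3 equiv, from N-ethyl-N-nitrosourea and aq. KOH, dried ethereal solution), Et2O/THF, -20 to 0 °C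
Reagents that add atoms: diazoethane, CC=[N+]=[N-]
Why: Arndt–Eistert-type acylation of a diazoalkane; the diazo carbon attacks the acid chloride, a second equivalent of diazoethane removes HCl as chloroethane, and at low temperature acylation should outrun dipolar addition to the ring double bonds.

Step 7
Reactants: 10 2-(2-diazopropanoyl)-6-hentriacontyl-4H-pyran-4-one; 11 ethoxyacetylene
Product: 16 7-ethoxy-2-hentriacontyl-5-hydroxy-8-methylchromen-4-one, via pyranyl methyl ketene 12 (not isolated), via vinylcyclobutenone 13 (not isolated), via dienylketene 14 (not isolated), via cyclohexadienone tautomer 15 (not isolated)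
Conditions: 11 (3 equiv), ClCH2CH2Cl (degassed, dilute), hν (>300 nm, Pyrex-filtered medium-pressure Hg lamp or 365 nm LED), 20 °C; evaporate excess 11; then PhMe, 80–100 °C
Reagents that add atoms: none
Why: Light above 300 nm expels N2 from 10 and the pyranyl group shifts from the carbonyl carbon to the diazo carbon (photochemical Wolff rearrangement, forming C8–C8a), giving ketene 12, which is a vinylketene through the pyranone C2=C3 bond. The electron-rich ynol ether 11 adds in a (2+2) cycloaddition, its unsubstituted carbon bonding to the ketene carbonyl carbon (C5–C6) and its oxygen-bearing carbon to the methyl-bearing carbon (C7–C8), and cyclobutenone 13 then opens reversibly by four-electron electrocyclic cleavage to dienylketene 14. Ring A is closed by a thermal six-electron (disrotatory) electrocyclization in which the ketene carbon bonds to pyranone C3 (C4a–C5), and dione 15 enolises to the chelated C5 phenol 16. The closest known reaction is the Danheiser benzannulation of aryl, heteroaryl and alkenyl alpha-diazo ketones with alkoxy- and siloxyalkynes. No stereocentre is formed; the selectivity needed is regiochemical, and it is secured by the polarisation of the ynol ether (nucleophilic CH terminus to the electrophilic ketene carbon) and by pyranone C3 being the only carbon available for closure, so OH, H, OEt and CH3 can only end up at C5, C6, C7 and C8. Long-wavelength light, which the diazo chromophore absorbs but the pyranone absorbs only weakly, should favour the Wolff shift over pyranone photoisomerisation, and the hydrogen-bonded C5 hydroxyl is too poor a nucleophile to be acylated by residual ketene.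

Step 8
Reactants: 16 7-ethoxy-2-hentriacontyl-5-hydroxy-8-methylchromen-4-one
Product: 17 2-hentriacontyl-5,7-dihydroxy-8-methylchromen-4-one (CNP0154031.0)
Conditions: BBr3 (4 equiv), CH2Cl2, -78 °C to rt; MeOH, then H2O
Reagents that add atoms: none
Why: Lewis-acid dealkylation of an aryl ethyl ether; boron coordinates O7 and bromide displaces the ethyl group by SN2, while the chromone carbonyl and C5 hydroxyl are only held as a borate chelate that water releases.

**Compound list**

1 | 1-triacontanol | CCCCCCCCCCCCCCCCCCCCCCCCCCCCCCO | starting material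
2 | 1-bromotriacontane | CCCCCCCCCCCCCCCCCCCCCCCCCCCCCCBr | intermediate
3 | acetylacetone (pentane-2,4-dione) | CC(=O)CC(C)=O | starting material
4 | pentatriacontane-2,4-dione | CCCCCCCCCCCCCCCCCCCCCCCCCCCCCCCC(=O)CC(C)=O | intermediate
5 | diethyl oxalate | CCOC(=O)C(=O)OCC | starting material
6 | ethyl 2,4,6-trioxoheptatriacontanoate (not isolated) | CCCCCCCCCCCCCCCCCCCCCCCCCCCCCCCC(=O)CC(=O)CC(=O)C(=O)OCC | intermediate
7 | ethyl 6-hentriacontyl-4-oxo-4H-pyran-2-carboxylate | CCCCCCCCCCCCCCCCCCCCCCCCCCCCCCCc1cc(=O)cc(C(=O)OCC)o1 | intermediate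
8 | 6-hentriacontyl-4-oxo-4H-pyran-2-carboxylic acid | CCCCCCCCCCCCCCCCCCCCCCCCCCCCCCCc1cc(=O)cc(C(=O)O)o1 | intermediate
9 | 6-hentriacontyl-4-oxo-4H-pyran-2-carbonyl chloride | CCCCCCCCCCCCCCCCCCCCCCCCCCCCCCCc1cc(=O)cc(C(Cl)=O)o1 | intermediate
10 | 2-(2-diazopropanoyl)-6-hentriacontyl-4H-pyran-4-one | CCCCCCCCCCCCCCCCCCCCCCCCCCCCCCCc1cc(=O)cc(C(=O)C(C)=[N+]=[N-])o1 | intermediate
11 | ethoxyacetylene | C#COCC | starting material
12 | 2-(6-hentriacontyl-4-oxo-4H-pyran-2-yl)prop-1-en-1-one, the methyl(pyranyl)ketene (not isolated) | CCCCCCCCCCCCCCCCCCCCCCCCCCCCCCCc1cc(=O)cc(C(C)=C=O)o1 | intermediate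
13 | 3-ethoxy-4-(6-hentriacontyl-4-oxo-4H-pyran-2-yl)-4-methylcyclobut-2-en-1-one, racemic (not isolated) | CCCCCCCCCCCCCCCCCCCCCCCCCCCCCCCc1cc(=O)cc(C2(C)C(=O)C=C2OCC)o1 | intermediate
14 | (3E)-3-ethoxy-4-(6-hentriacontyl-4-oxo-4H-pyran-2-yl)penta-1,3-dien-1-one, pyranyl and ketenyl groups cis (not isolated) | CCCCCCCCCCCCCCCCCCCCCCCCCCCCCCCc1cc(=O)cc(/C(C)=C(\C=C=O)OCC)o1 | intermediate
15 | 7-ethoxy-2-hentriacontyl-8-methyl-4aH-chromene-4,5-dione, racemic (not isolated) | CCCCCCCCCCCCCCCCCCCCCCCCCCCCCCCC1=CC(=O)C2C(=O)C=C(OCC)C(C)=C2O1 | intermediate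
16 | 7-ethoxy-2-hentriacontyl-5-hydroxy-8-methylchromen-4-one | CCCCCCCCCCCCCCCCCCCCCCCCCCCCCCCc1cc(=O)c2c(O)cc(OCC)c(C)c2o1 | intermediate
17 | 2-hentriacontyl-5,7-dihydroxy-8-methylchromen-4-one (CNP0154031.0) | CCCCCCCCCCCCCCCCCCCCCCCCCCCCCCCc1cc(=O)c2c(O)cc(O)c(C)c2o1 | target

**Totals**

Total step count: 8. Longest linear sequence: 8 steps (1 to 17).

**Steps most likely to fail**

Step 7. After loss of N2 the methyl-bearing carbene may undergo 1,2-hydrogen shift to a vinyl ketone instead of the Wolff shift, the pyranone may photoisomerise, or ketene 12 may dimerise before the alkyne traps it. The fallback builds ring A from a bought arene and closes the pyranone ring classically; it sets out from bromide 2 and returns to the route at target 17. Commercial 2-hydroxy-4,6-dimethoxyacetophenone is condensed with ethyl acetate (NaH, THF) to 1-(2-hydroxy-4,6-dimethoxyphenyl)butane-1,3-dione F1, which HCl in AcOH cyclises to 5,7-dimethoxy-2-methylchromen-4-one F2. The 2-methyl group is deprotonated (LiN(iPr)2, THF, -78 °C) and the lateral anion alkylated with 2 to give 2-hentriacontyl-5,7-dimethoxychromen-4-one F3. Iodination (N-iodosuccinimide, CF3CO2H), expected at C8 in the 5,7-dimethoxychromone series, should give 2-hentriacontyl-8-iodo-5,7-dimethoxychromen-4-one F4. Suzuki–Miyaura methylation (trimethylboroxine, Pd(PPh3)4, K2CO3, dioxane) then gives 2-hentriacontyl-5,7-dimethoxy-8-methylchromen-4-one F5, and BBr3 removes both methyl groups to give 17.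

Step 6. Diazoethane may add as a 1,3-dipole to the electron-poor ring double bond next to the acyl chloride, or be consumed by HCl faster than it is acylated. The fallback replaces diazoalkane acylation by diazo transfer; it sets out from acid 8 and returns at diazo ketone 10. Acid 8 is activated with carbonyldiimidazole and treated with MeNHOMe·HCl to give 6-hentriacontyl-N-methoxy-N-methyl-4-oxo-4H-pyran-2-carboxamide F6. EtMgBr (THF, -78 °C) converts it into 6-hentriacontyl-2-propanoyl-4H-pyran-4-one F7. Its lithium enolate (LiN(SiMe3)2, THF, -78 °C) is acylated with 2,2,2-trifluoroethyl trifluoroacetate to 4,4,4-trifluoro-1-(6-hentriacontyl-4-oxo-4H-pyran-2-yl)-2-methylbutane-1,3-dione F8. This is not isolated but treated with methanesulfonyl azide, Et3N and water in MeCN (detrifluoroacetylative diazo transfer) to give 10.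

Step 3. The second deprotonation of 4 may occur at the C5 methylene instead of the methyl group, the dianion may condense twice with diethyl oxalate, or the waxy lithium enolate may precipitate before it reacts. The fallback makes the pyranone first and attaches the chain last; it sets out from 3, 5 and 2 and returns at ester 7. Compounds 3 and 5 are condensed (NaOEt, EtOH) to ethyl 2,4,6-trioxoheptanoate F9, which is cyclised without isolation (HCl, EtOH) to ethyl 6-methyl-4-oxo-4H-pyran-2-carboxylate F10. SeO2 (dioxane, reflux) oxidises the activated methyl group to ethyl 6-formyl-4-oxo-4H-pyran-2-carboxylate F11. Bromide 2 and PPh3 (PhMe, reflux) give triacontyl(triphenyl)phosphonium bromide F12, whose ylide (NaN(SiMe3)2, THF, -78 °C) undergoes Wittig olefination with F11 to ethyl 6-[(1Z)-hentriacont-1-en-1-yl]-4-oxo-4H-pyran-2-carboxylate F13. Hydrogenation of the side-chain alkene (H2, Pd on carbon, EtOAc, one equivalent) gives 7.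

**Further compounds**

F1 | step 7 | 1-(2-hydroxy-4,6-dimethoxyphenyl)butane-1,3-dione | CC(=O)CC(=O)c1c(O)cc(OC)cc1OC
F2 | step 7 | 5,7-dimethoxy-2-methylchromen-4-one | Cc1cc(=O)c2c(OC)cc(OC)cc2o1
F3 | step 7 | 2-hentriacontyl-5,7-dimethoxychromen-4-one | CCCCCCCCCCCCCCCCCCCCCCCCCCCCCCCc1cc(=O)c2c(OC)cc(OC)cc2o1
F4 | step 7 | 2-hentriacontyl-8-iodo-5,7-dimethoxychromen-4-one | CCCCCCCCCCCCCCCCCCCCCCCCCCCCCCCc1cc(=O)c2c(OC)cc(OC)c(I)c2o1
F5 | step 7 | 2-hentriacontyl-5,7-dimethoxy-8-methylchromen-4-one | CCCCCCCCCCCCCCCCCCCCCCCCCCCCCCCc1cc(=O)c2c(OC)cc(OC)c(C)c2o1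
F6 | step 6 | 6-hentriacontyl-N-methoxy-N-methyl-4-oxo-4H-pyran-2-carboxamide | CCCCCCCCCCCCCCCCCCCCCCCCCCCCCCCc1cc(=O)cc(C(=O)N(C)OC)o1
F7 | step 6 | 6-hentriacontyl-2-propanoyl-4H-pyran-4-one | CCCCCCCCCCCCCCCCCCCCCCCCCCCCCCCc1cc(=O)cc(C(=O)CC)o1
F8 | step 6 | 4,4,4-trifluoro-1-(6-hentriacontyl-4-oxo-4H-pyran-2-yl)-2-methylbutane-1,3-dione | CCCCCCCCCCCCCCCCCCCCCCCCCCCCCCCc1cc(=O)cc(C(=O)C(C)C(=O)C(F)(F)F)o1
F9 | step 3 | ethyl 2,4,6-trioxoheptanoate | CC(=O)CC(=O)CC(=O)C(=O)OCC
F10 | step 3 | ethyl 6-methyl-4-oxo-4H-pyran-2-carboxylate | Cc1cc(=O)cc(C(=O)OCC)o1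
F11 | step 3 | ethyl 6-formyl-4-oxo-4H-pyran-2-carboxylate | O=Cc1cc(=O)cc(C(=O)OCC)o1
F12 | step 3 | triacontyl(triphenyl)phosphonium bromide | CCCCCCCCCCCCCCCCCCCCCCCCCCCCCC[P+](c1ccccc1)(c1ccccc1)c1ccccc1.[Br-]
F13 | step 3 | ethyl 6-[(1Z)-hentriacont-1-en-1-yl]-4-oxo-4H-pyran-2-carboxylate | CCCCCCCCCCCCCCCCCCCCCCCCCCCCC/C=C\c1cc(=O)cc(C(=O)OCC)o1
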